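**Retrosynthetic overview**
- Target ⇐ its 6,5'-di-O-benzyl ether (final hydrogenolysis) ⇐ 3-O-methylation of the corresponding flavonol.
- The pyranone ring (ring C) is the only ring built; it is closed last, by Algar–Flynn–Oyamada oxidative cyclisation of a 2'-hydroxychalcone.
- The chalcone Cα–Cβ bond is the key C–C bond: an intermolecular Claisen–Schmidt aldol condensation of a ring-A acetophenone with a ring-B benzaldehyde.
- Ring-A ketone ⇐ paeonol (Elbs para-hydroxylation, selective 5-O-benzylation).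
- Ring-B aldehyde ⇐ 2,4-dimethoxybenzaldehyde (Dakin-type oxidation, benzylation, Vilsmeier formylation); rings A and B are bought as arenes.

Assumption: the target has no stereocentre (it is achiral), so no enantiocontrol is needed; the route delivers the single compound drawn.

**Route**

Step 1
Reactants: 1 paeonol (1-(2-hydroxy-4-methoxyphenyl)ethan-1-one)
Product: 3 1-(2,5-dihydroxy-4-methoxyphenyl)ethan-1-one, via aryl sulfate 2 (not isolated)
Conditions: K2S2O8, 10% aq NaOH, 0 °C → rt, 24 h; then conc. HCl, 90 °C, 1 h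
Reagents that add atoms: potassium peroxodisulfate, [K+].[K+].[O-]S(=O)(=O)OOS(=O)(=O)[O-]
Why: Elbs persulfate oxidation: the phenoxide attacks the peroxide oxygen through C-5 (the free position para to OH, also activated by the ortho OMe) to give sulfate 2, which hot acid hydrolyses at S–O to the hydroquinone; no stereocentre.

Step 2
Reactants: 3 1-(2,5-dihydroxy-4-methoxyphenyl)ethan-1-one
Product: 4 1-[5-(benzyloxy)-2-hydroxy-4-methoxyphenyl]ethan-1-one
Conditions: BnBr (1.05 eq), K2CO3 (1.1 eq), acetone, reflux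
Reagents that add atoms: benzyl bromide, BrCc1ccccc1
Why: Selective Williamson etherification: the 2-OH is tied up in a hydrogen bond to the acetyl C=O, so one equivalent of BnBr with weak base alkylates only the free 5-OH.

Step 3
Reactants: 5 2,4-dimethoxybenzaldehyde
Product: 7 2,4-dimethoxyphenol, via aryl formate 6 (not isolated)
Conditions: mCPBA, CH2Cl2, 0 °C → rt; then 10% aq NaOH, MeOH, rt; then dil. HCl
Reagents that add atoms: 3-chloroperoxybenzoic acid, OOC(=O)c1cccc(Cl)c1
Why: Baeyer–Villiger (Dakin-type) oxidation: the electron-rich aryl group migrates in the Criegee intermediate to give formate 6, which is saponified in the same flask.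

Step 4
Reactants: 7 2,4-dimethoxyphenol
Product: 8 1-(benzyloxy)-2,4-dimethoxybenzene
Conditions: BnBr, K2CO3, DMF, 60 °C
Reagents that add atoms: benzyl bromide, BrCc1ccccc1
Why: Plain Williamson ether synthesis on the only phenol present.

Step 5
Reactants: 8 1-(benzyloxy)-2,4-dimethoxybenzene
Product: 10 5-(benzyloxy)-2,4-dimethoxybenzaldehyde, via aryl iminium salt 9 (not isolated)
Conditions: POCl3 (1.5 eq), DMF, 0 → 70 °C, 3 h; then ice–water, rt
Reagents that add atoms: N,N-dimethylformamide, CN(C)C=O (formyl carbon); water, O (aldehyde oxygen, on hydrolysis of 9)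
Why: Vilsmeier–Haack formylation attacks C-5, the only unhindered position activated by two alkoxy groups (para to 2-OMe, ortho to 4-OMe), as in 1,2,4-trimethoxybenzene → asaraldehyde; the benzyl ether is inert.

Step 6
Reactants: 4 1-[5-(benzyloxy)-2-hydroxy-4-methoxyphenyl]ethan-1-one; 10 5-(benzyloxy)-2,4-dimethoxybenzaldehyde
Product: 12 (E)-1-[5-(benzyloxy)-2-hydroxy-4-methoxyphenyl]-3-[5-(benzyloxy)-2,4-dimethoxyphenyl]prop-2-en-1-one, via aldol adduct 11 (not isolated)
Conditions: 50% aq KOH, EtOH–THF, rt, 48–72 h; then dil. HCl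
Reagents that add atoms: none
Why: Claisen–Schmidt (crossed aldol) condensation: the ketone enolate adds to the non-enolisable aldehyde and E1cB dehydration of racemic aldol 11 gives the conjugated E-enone, which removes the transient stereocentre.

Step 7
Reactants: 12 (E)-1-[5-(benzyloxy)-2-hydroxy-4-methoxyphenyl]-3-[5-(benzyloxy)-2,4-dimethoxyphenyl]prop-2-en-1-one
Product: 14 6-(benzyloxy)-2-[5-(benzyloxy)-2,4-dimethoxyphenyl]-3-hydroxy-7-methoxy-4H-chromen-4-one, via trans-dihydroflavonol 13 (not isolated)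
Conditions: 30% H2O2, 2 M aq NaOH, MeOH–THF, 0 °C → rt, 16 h; then dil. HCl
Reagents that add atoms: hydrogen peroxide, OO
Why: Algar–Flynn–Oyamada reaction: alkaline H2O2 cyclises the 2'-hydroxychalcone oxidatively to racemic trans-dihydroflavonol 13, which is dehydrogenated in situ to the flavonol; with no 6'-substituent (H-5 in the flavone) flavonol rather than aurone forms, and both transient stereocentres are erased.

Step 8
Reactants: 14 6-(benzyloxy)-2-[5-(benzyloxy)-2,4-dimethoxyphenyl]-3-hydroxy-7-methoxy-4H-chromen-4-one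
Product: 15 6-(benzyloxy)-2-[5-(benzyloxy)-2,4-dimethoxyphenyl]-3,7-dimethoxy-4H-chromen-4-one
Conditions: MeI, K2CO3, DMF, rt
Reagents that add atoms: iodomethane, CI
Why: Williamson O-methylation of the acidic enolic 3-OH, the only free hydroxyl in 14.

Step 9
Reactants: 15 6-(benzyloxy)-2-[5-(benzyloxy)-2,4-dimethoxyphenyl]-3,7-dimethoxy-4H-chromen-4-one
Product: 16 6-hydroxy-2-(5-hydroxy-2,4-dimethoxyphenyl)-3,7-dimethoxy-4H-chromen-4-one
Conditions: H2 (1 atm), 10% Pd/C, THF–MeOH, rt
Reagents that add atoms: none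
Why: Catalytic hydrogenolysis cleaves both benzyl aryl ethers, while the tetrasubstituted chromone C2=C3 (a vinylogous ester), the ketone and the methyl ethers are untouched at 1 atm and rt.

**Compound list**
1 | paeonol, 1-(2-hydroxy-4-methoxyphenyl)ethan-1-one | CC(=O)c1ccc(OC)cc1O | starting material
2 | potassium 5-acetyl-4-hydroxy-2-methoxyphenyl sulfate (drawn as the mono-potassium salt) | CC(=O)c1cc(OS(=O)(=O)[O-])c(OC)cc1O.[K+] | intermediate
3 | 1-(2,5-dihydroxy-4-methoxyphenyl)ethan-1-one | CC(=O)c1cc(O)c(OC)cc1O | intermediate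
4 | 1-[5-(benzyloxy)-2-hydroxy-4-methoxyphenyl]ethan-1-one | CC(=O)c1cc(OCc2ccccc2)c(OC)cc1O | intermediate
5 | 2,4-dimethoxybenzaldehyde | COc1ccc(C=O)c(OC)c1 | starting material
6 | 2,4-dimethoxyphenyl formate | COc1ccc(OC=O)c(OC)c1 | intermediate
7 | 2,4-dimethoxyphenol | COc1ccc(O)c(OC)c1 | intermediate
8 | 1-(benzyloxy)-2,4-dimethoxybenzene | COc1ccc(OCc2ccccc2)c(OC)c1 | intermediate
9 | N-{[5-(benzyloxy)-2,4-dimethoxyphenyl]methylidene}-N-methylmethanaminium dichlorophosphate (counter-ion from POCl3 and the DMF oxygen) | C[N+](C)=Cc1cc(OCc2ccccc2)c(OC)cc1OC.[O-]P(=O)(Cl)Cl | intermediate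
10 | 5-(benzyloxy)-2,4-dimethoxybenzaldehyde | O=Cc1cc(OCc2ccccc2)c(OC)cc1OC | intermediate
11 | 1-[5-(benzyloxy)-2-hydroxy-4-methoxyphenyl]-3-[5-(benzyloxy)-2,4-dimethoxyphenyl]-3-hydroxypropan-1-one (racemic) | COc1cc(O)c(C(=O)CC(O)c2cc(OCc3ccccc3)c(OC)cc2OC)cc1OCc1ccccc1 | intermediate
12 | (E)-1-[5-(benzyloxy)-2-hydroxy-4-methoxyphenyl]-3-[5-(benzyloxy)-2,4-dimethoxyphenyl]prop-2-en-1-one | COc1cc(O)c(C(=O)/C=C/c2cc(OCc3ccccc3)c(OC)cc2OC)cc1OCc1ccccc1 | intermediate
13 | rac-(2R,3R)-6-(benzyloxy)-2-[5-(benzyloxy)-2,4-dimethoxyphenyl]-3-hydroxy-7-methoxychroman-4-one (trans, racemic; 2R,3R enantiomer drawn) | COc1cc(OC)c([C@H]2Oc3cc(OC)c(OCc4ccccc4)cc3C(=O)[C@@H]2O)cc1OCc1ccccc1 | intermediate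
14 | 6-(benzyloxy)-2-[5-(benzyloxy)-2,4-dimethoxyphenyl]-3-hydroxy-7-methoxy-4H-chromen-4-one | COc1cc(OC)c(-c2oc3cc(OC)c(OCc4ccccc4)cc3c(=O)c2O)cc1OCc1ccccc1 | intermediate
15 | 6-(benzyloxy)-2-[5-(benzyloxy)-2,4-dimethoxyphenyl]-3,7-dimethoxy-4H-chromen-4-one | COc1cc(OC)c(-c2oc3cc(OC)c(OCc4ccccc4)cc3c(=O)c2OC)cc1OCc1ccccc1 | intermediate
16 | 6,5'-dihydroxy-3,7,2',4'-tetramethoxyflavone, 6-hydroxy-2-(5-hydroxy-2,4-dimethoxyphenyl)-3,7-dimethoxy-4H-chromen-4-one (achiral) | COc1cc(OC)c(-c2oc3cc(OC)c(O)cc3c(=O)c2OC)cc1O | target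

**Totals**
Total step count: 9 (steps 1–2 make the ring-A ketone, steps 3–5 the ring-B aldehyde, steps 6–9 are the common end).
Longest linear sequence: 7 steps (5 → 7 → 8 → 10 → 12 → 14 → 15 → 16, i.e. steps 3–9).

**Three steps most likely to fail**

Step 1 (Elbs oxidation; conversion is usually modest, with recovered 1 and some over-oxidation). The fallback sets out from 1 and replaces the peroxide chemistry by halogenation and C–O coupling. NBS in MeCN at 0 °C brominates the same C-5 position (para to OH, ortho to OMe) to give 1-(5-bromo-2-hydroxy-4-methoxyphenyl)ethan-1-one F1. Pd-catalysed hydroxylation of the aryl bromide (Pd2(dba)3, tBuXPhos, KOH, dioxane–H2O, 100 °C, then HCl) then comes back to the route at 3.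

Step 6 (Claisen–Schmidt; the 2'-phenoxide deactivates the ketone and the aldehyde is very electron-rich, so the condensation can stall). The fallback sets out from 4 and removes the phenoxide by protection. NaH and MOMCl in DMF at 0 °C give 1-[5-(benzyloxy)-4-methoxy-2-(methoxymethoxy)phenyl]ethan-1-one F2. Its methyl ketone condenses readily with 10 (KOH, EtOH, rt) to (E)-1-[5-(benzyloxy)-4-methoxy-2-(methoxymethoxy)phenyl]-3-[5-(benzyloxy)-2,4-dimethoxyphenyl]prop-2-en-1-one F3. HCl in MeOH–THF at 40 °C cleaves the acetal and comes back to the route at 12.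

Step 7 (AFO; the ortho-methoxy B ring can slow cyclisation or leave dihydroflavonol or aurone by-products). The fallback sets out from 12 and separates ring closure from C-3 oxygenation. Catalytic I2 in DMSO at 130 °C cyclises and dehydrogenates the chalcone to 6-(benzyloxy)-2-[5-(benzyloxy)-2,4-dimethoxyphenyl]-7-methoxy-4H-chromen-4-one F4. Dimethyldioxirane in acetone–CH2Cl2 at 0 °C epoxidises the C2=C3 bond to the racemic flavone 2,3-epoxide F5. Catalytic TsOH in CH2Cl2 opens it at C-2 and, after loss of H-3, gives the 3-hydroxyflavone, coming back to the route at 14.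

**Further compounds**
F1 | step 1 | 1-(5-bromo-2-hydroxy-4-methoxyphenyl)ethan-1-one | CC(=O)c1cc(Br)c(OC)cc1O
F2 | step 6 | 1-[5-(benzyloxy)-4-methoxy-2-(methoxymethoxy)phenyl]ethan-1-one | CC(=O)c1cc(OCc2ccccc2)c(OC)cc1OCOC
F3 | step 6 | (E)-1-[5-(benzyloxy)-4-methoxy-2-(methoxymethoxy)phenyl]-3-[5-(benzyloxy)-2,4-dimethoxyphenyl]prop-2-en-1-one | COCOc1cc(OC)c(OCc2ccccc2)cc1C(=O)/C=C/c1cc(OCc2ccccc2)c(OC)cc1OC
F4 | step 7 | 6-(benzyloxy)-2-[5-(benzyloxy)-2,4-dimethoxyphenyl]-7-methoxy-4H-chromen-4-one | COc1cc(OC)c(-c2oc3cc(OC)c(OCc4ccccc4)cc3c(=O)c2)cc1OCc1ccccc1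
F5 | step 7 | 6-(benzyloxy)-2-[5-(benzyloxy)-2,4-dimethoxyphenyl]-2,3-epoxy-7-methoxychroman-4-one (racemic, cis-fused epoxide; one enantiomer drawn) | COc1cc(OC)c([C@@]23Oc4cc(OC)c(OCc5ccccc5)cc4C(=O)[C@@H]2O3)cc1OCc1ccccc1
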